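**Plan**

- Numbering is that of the labdanes: decalin C1–C10, C17 the exocyclic CH2 on C8, C18/C19 the two CH2OH groups on C4, C20 the methyl on C10, C11–C16 the chain and butenolide. The SMILES puts H5, C20, C11 and the 3-OH on one face, so the decalin is cis-fused, (3R,5R,9R,10S).
- Retrosynthetic cuts, in order: C12=C13 (cross-metathesis, after a 1,3-hydrogen shift), C8=C17 (methylenation), C9–C11 together with C10–C20 (conjugate methylation–allylation), C4–C18 and C4–C19 (two aldol additions to formaldehyde).
- Forward: both rings come from 6-methoxy-2-tetralone (1). Its saturated ring is ring A and its anisole ring becomes ring B by Birch reduction, so no ring is closed later; the chain is joined last on the allyl handle.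
- Enabling feature: ring B carries the sp2 carbon C8 next to C9 and C10, so a C8 ketone conjugated with C9=C10 offers C10 (β) to the methyl group and C9 (α) to the side chain. In 1 the methoxy carbon is C8, the ketone carbon is C3 and the benzylic α-carbon is C4.
- Stereochemistry: C5 from an amine-catalysed enantioselective γ-protonation; C10 and C9 from the key step, both relative to C5; C3 from a thermodynamically controlled dissolving-metal reduction.

Key step: step 6

Assumption: the sense of induction of the cinchona amine in step 5 cannot be predicted for this substrate; the pseudo-enantiomer that gives the (5R) enone is chosen by trial.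

**Route**

Step 1
Reactants: 1 6-methoxy-2-tetralone; 2 formaldehyde (37% aqueous)
Product: 3 1,1-bis(hydroxymethyl)-6-methoxy-3,4-dihydronaphthalen-2(1H)-one
Conditions: aq. HCHO (2.5 equiv), KHCO3 (0.3 equiv), THF/H2O, 0 °C → rt, Ar
Reagents that add atoms: formaldehyde (second equivalent), C=O
Why: Two successive base-mediated aldol additions (hydroxymethylations) consume two molecules of formaldehyde at the same carbon: C1 of the tetralone (C4 of the target) is benzylic as well as α to the ketone and is enolised by bicarbonate far more readily than C3, and once quaternary it can no longer dehydrate; no stereocentre arises.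

Step 2
Reactants: 3 1,1-bis(hydroxymethyl)-6-methoxy-3,4-dihydronaphthalen-2(1H)-one
Product: 4 2',2'-di-tert-butyl-6-methoxy-3,4-dihydro-2H-spiro[naphthalene-1,5'-[1,3,2]dioxasilinan]-2-one
Conditions: tBu2Si(OTf)2, 2,6-lutidine, CH2Cl2, 0 °C
Reagents that add atoms: di-tert-butylsilyl bis(trifluoromethanesulfonate), CC(C)(C)[Si](OS(=O)(=O)C(F)(F)F)(OS(=O)(=O)C(F)(F)F)C(C)(C)C
Why: Cyclic silylene formation on a 1,3-diol gives a six-membered dioxasilinane that removes the retro-aldol pathway, keeps C4 non-stereogenic, and is expected to survive dissolving metal, cuprate and weak acid while staying cleavable by fluoride.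

Step 3
Reactants: 4 spiro-silylene ketone
Product: 5 ethylene ketal of 4 (dioxolane at C3, spiro-dioxasilinane at C4, anisole ring intact)
Conditions: TMSOCH2CH2OTMS, TMSOTf (cat.), CH2Cl2, −78 → −20 °C
Reagents that add atoms: 1,2-bis(trimethylsilyloxy)ethane, C[Si](C)(C)OCCO[Si](C)(C)C
Why: Aprotic ketalisation with the bis-silyl ether of ethylene glycol under TMSOTf catalysis, driven by formation of hexamethyldisiloxane, suits a ketone flanked by a quaternary carbon and leaves the silylene untouched.

Step 4
Reactants: 5 anisole ketal
Product: 7 β,γ-unsaturated 8-ketone (C5=C10 alkene; C3 dioxolane; C4 spiro-silylene), via dihydroanisole enol ether 6 (not isolated)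
Conditions: Li, NH3(l), THF, t-BuOH, −78 → −33 °C; MeOH; then (CO2H)2, THF/H2O, rt
Reagents that add atoms: water, O
Why: Birch reduction of the anisole leaves double bonds at the methoxy-bearing carbon and between the two alkyl-substituted ring carbons (C7=C8 and C5=C10), and oxalic acid then hydrolyses only the enol ether, giving the unconjugated C8 ketone with dioxolane and silylene in place.

Step 5
Reactants: 7 β,γ-unsaturated 8-ketone
Product: 8 (5R)-8-oxo-9(10)-ene (conjugated octalenone with 5-H; C3 dioxolane; C4 spiro-silylene)
Conditions: 9-amino-9-deoxy-epi-quinine or 9-amino-9-deoxy-epi-quinidine (10 mol %; the one selected to give (5R)-8), PhCO2H (20 mol %), toluene, 0 °C → rt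
Reagents that add atoms: none
Why: Amine-catalysed enantioselective olefin isomerisation (iminium–dienamine catalysis): the primary amine condenses at C8, the dienamine C8=C9–C10=C5 is protonated at C5 on one face by the protonated quinuclidine of the catalyst, and hydrolysis releases the conjugated enone, so C5 is set under catalyst control and conjugation drives the reaction.

Step 6
Reactants: 8 (5R)-enone; 9 allyl iodide
Product: 11 (5R,9S,10R)-9-allyl-10-methyl-cis-decal-8-one (C3 dioxolane; C4 spiro-silylene; H5 CH3 allyl on one face), via lithium C8–C9 enolate 10 (not isolated)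
Conditions: Me2CuLi (from MeLi, CuI; 2.5 equiv), Et2O, −20 → 0 °C; then allyl iodide (5 equiv), HMPA, THF, −40 °C → rt; aq. NH4Cl/NH3
Reagents that add atoms: lithium dimethylcuprate, [Li+].C[Cu-]C
Why: Me2CuLi forms the usual copper–enone π-complex with 8 and delivers methyl to the β-carbon C10, leaving the lithium enolate 10 with its double bond fixed between C8 and C9; once HMPA/THF is added this enolate is C-allylated by allyl iodide in an SN2 reaction, so C10–C20 and C9–C11 are made in one flask and no ring is closed. The nearest precedent in type is the addition of lithium dimethylcuprate to Δ1(9)-2-octalones, which gives cis-fused 9-methyldecalones, combined with alkylation of the enolate so generated before it can equilibrate. At C10 the methyl group is expected to enter ring B axially on the face that carries H5, because the opposite face is syn-axial to C4 and to the axial CH2O arm of its spiro ring; this makes the ring fusion cis. At C9 the enolate should react through the half-chair that keeps the quaternary C4 equatorial on ring B, in which the C10–C1 bond is axial, and allyl iodide attacks anti to that bond on the convex face, placing C11 cis to the new methyl group. The step needs 1,4- over 1,2-addition, C- over O-allylation and no enolate equilibration towards C7; the soft cuprate, the soft allylic iodide in excess at low temperature, and a neutral work-up (C9 stays epimerisable until step 7) are meant to secure these.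

Step 7
Reactants: 11 9-allyl-10-methyl-cis-decal-8-one
Product: 12 (5R,9R,10S)-9-allyl-10-methyl-8-methylidene-cis-decalin (C3 dioxolane; C4 spiro-silylene)
Conditions: Zn, CH2Br2, TiCl4, THF/CH2Cl2, 0 °C → rt
Reagents that add atoms: dibromomethane, BrCBr
Why: Lombardo methylenation with the non-basic zinc–titanium methylene reagent converts the hindered, enolisable C8 ketone into the exocyclic alkene without epimerising C9 and tolerates ketal, silylene and the allyl group.

Step 8
Reactants: 12 8-methylidene ketal
Product: 13 (5R,9R,10S)-9-allyl-10-methyl-8-methylidene-cis-decal-3-one (C4 spiro-silylene)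
Conditions: PPTS, acetone/H2O, 50 °C
Reagents that add atoms: water, O
Why: Acid-catalysed ketal hydrolysis with pyridinium tosylate frees the C3 ketone, while the dioxasilinane and the 1,1-disubstituted alkene are expected to withstand this weak acid.

Step 9
Reactants: 13 3-ketone
Product: 14 (3R,5R,9R,10S)-3-alcohol of 13 (3-OH cis to H5 and to the C10 methyl)
Conditions: Li, NH3(l), THF, t-BuOH, −78 °C; NH4Cl
Reagents that add atoms: none
Why: Dissolving-metal reduction of a hindered cyclohexanone gives the thermodynamically preferred alcohol, which in the favoured chair pair (C4 equatorial on ring B, C10 methyl axial on ring A) is the equatorial 3-OH on the face of H5 and the methyl group, because its epimer would be syn-axial to C6; the isolated alkenes are not reduced.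

Step 10
Reactants: 14 3-alcohol; 15 α-methylene-γ-butyrolactone
Product: 16 (E)-α-alkylidene-γ-butyrolactone (C9–CH2–CH=C13; decalin as in 14)
Conditions: 15 (4 equiv), second-generation Hoveyda–Grubbs catalyst RuCl2(H2IMes)(=CH-C6H4-2-OiPr) (10 mol %), 2,6-dichloro-1,4-benzoquinone (10 mol %), CH2Cl2, 40 °C
Reagents that add atoms: none
Why: Olefin cross-metathesis between the monosubstituted allyl terminus and the 1,1-disubstituted alkene of 15 in excess should give the E-alkylidene lactone; the hindered C8 methylene is not expected to enter the cycle and the quinone suppresses ruthenium hydride side reactions.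

Step 11
Reactants: 16 (E)-alkylidene lactone
Product: 17 silylene-protected target (3-substituted furan-2(5H)-one on the C9 ethyl chain)
Conditions: RhCl3·3H2O (10 mol %), EtOH, 75 °C
Reagents that add atoms: none
Why: Rhodium-hydride-mediated 1,3-hydrogen shift, the known exo-to-endo isomerisation of α-alkylidene-γ-butyrolactones and 2-alkylidenecycloalkanones, moves the double bond from C12=C13 to the thermodynamically preferred C13=C14 position of the butenolide; no stereocentre is touched.

Step 12
Reactants: 17 silylene-protected target
Product: 18 3-{2-[(1R,4aR,6R,8aS)-6-hydroxy-5,5-bis(hydroxymethyl)-8a-methyl-2-methylidenedecahydronaphthalen-1-yl]ethyl}furan-2(5H)-one (target)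
Conditions: HF·pyridine, pyridine/THF, 0 °C → rt
Reagents that add atoms: none
Why: Fluoride-mediated cleavage of the silylene (Si–F bond formation) releases the two primary alcohols under conditions that leave the butenolide, the exocyclic alkene and the secondary alcohol unchanged.

**Compound list**

1 | 6-methoxy-2-tetralone (6-methoxy-3,4-dihydronaphthalen-2(1H)-one) | COc1ccc2c(c1)CCC(=O)C2 | starting material
2 | formaldehyde | C=O | starting material
3 | 1,1-bis(hydroxymethyl)-6-methoxy-3,4-dihydronaphthalen-2(1H)-one | COc1ccc2c(c1)CCC(=O)C2(CO)CO | intermediate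
4 | 2',2'-di-tert-butyl-6-methoxy-3,4-dihydro-2H-spiro[naphthalene-1,5'-[1,3,2]dioxasilinan]-2-one | COc1ccc2c(c1)CCC(=O)C23CO[Si](C(C)(C)C)(C(C)(C)C)OC3 | intermediate
5 | ethylene ketal of 4 (C3 dioxolane, C4 spiro-dioxasilinane) | COc1ccc2c(c1)CCC4(OCCO4)C23CO[Si](C(C)(C)C)(C(C)(C)C)OC3 | intermediate
6 | dihydroanisole from 5 (enol ether C7=C8(OMe), alkene C5=C10) | COC1=CCC2=C(C1)CCC4(OCCO4)C23CO[Si](C(C)(C)C)(C(C)(C)C)OC3 | intermediate (not isolated)
7 | β,γ-unsaturated 8-ketone (C5=C10; C3 dioxolane; C4 spiro-silylene) | O=C1CCC2=C(C1)CCC4(OCCO4)C23CO[Si](C(C)(C)C)(C(C)(C)C)OC3 | intermediate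
8 | (5R)-8-oxo-9(10)-ene, conjugated octalenone (C3 dioxolane; C4 spiro-silylene) | O=C1CC[C@H]2C3(CO[Si](C(C)(C)C)(C(C)(C)C)OC3)C4(OCCO4)CCC2=C1 | intermediate
9 | allyl iodide (3-iodoprop-1-ene) | C=CCI | starting material
10 | lithium C8–C9 enolate of the (5R,10R)-10-methyl-cis-decal-8-one | [Li+].[O-]C=1CC[C@H]2C3(CO[Si](C(C)(C)C)(C(C)(C)C)OC3)C4(OCCO4)CC[C@@]2(C)C=1 | intermediate (not isolated)
11 | (5R,9S,10R)-9-allyl-10-methyl-cis-decal-8-one (C3 dioxolane; C4 spiro-silylene; H5, CH3 and allyl cis) | O=C1CC[C@H]2C3(CO[Si](C(C)(C)C)(C(C)(C)C)OC3)C4(OCCO4)CC[C@@]2(C)[C@@H]1CC=C | intermediate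
12 | (5R,9R,10S)-9-allyl-10-methyl-8-methylidene-cis-decalin (C3 dioxolane; C4 spiro-silylene) | C=C1CC[C@H]2C3(CO[Si](C(C)(C)C)(C(C)(C)C)OC3)C4(OCCO4)CC[C@@]2(C)[C@@H]1CC=C | intermediate
13 | (5R,9R,10S)-9-allyl-10-methyl-8-methylidene-cis-decal-3-one (C4 spiro-silylene) | C=C1CC[C@H]2C3(CO[Si](C(C)(C)C)(C(C)(C)C)OC3)C(=O)CC[C@@]2(C)[C@@H]1CC=C | intermediate
14 | (3R,5R,9R,10S)-3-alcohol of 13 (3-OH cis to H5 and C10 methyl) | C=C1CC[C@H]2C3(CO[Si](C(C)(C)C)(C(C)(C)C)OC3)[C@H](O)CC[C@@]2(C)[C@@H]1CC=C | intermediate
15 | α-methylene-γ-butyrolactone (3-methylideneoxolan-2-one) | C=C1CCOC1=O | starting material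
16 | (E)-α-alkylidene-γ-butyrolactone from 14 (C12=C13 exocyclic to the lactone) | C=C1CC[C@H]2C3(CO[Si](C(C)(C)C)(C(C)(C)C)OC3)[C@H](O)CC[C@@]2(C)[C@@H]1C/C=C1\CCOC1=O | intermediate
17 | silylene-protected target (endocyclic butenolide, C13=C14) | C=C1CC[C@H]2C3(CO[Si](C(C)(C)C)(C(C)(C)C)OC3)[C@H](O)CC[C@@]2(C)[C@@H]1CCC1=CCOC1=O | intermediate
18 | 3-{2-[(1R,4aR,6R,8aS)-6-hydroxy-5,5-bis(hydroxymethyl)-8a-methyl-2-methylidenedecahydronaphthalen-1-yl]ethyl}furan-2(5H)-one | C=C1CC[C@H]2C(CO)(CO)[C@H](O)CC[C@@]2(C)[C@@H]1CCC1=CCOC1=O | target

**Step count and risks**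

Total steps: 12. Longest linear sequence: 12 steps from 1 (the route is fully linear).

Steps most likely to fail:

1. Step 11. The rhodium hydride may not discriminate between the two alkenes and may also move the C8(17) exocyclic double bond into ring B, or the isomerisation may stall short of completion. The fallback sets out from 16 and replaces the hydrogen shift by reduction and re-oxidation at sulfur. Conjugate reduction with [(Ph3P)CuH]6 in toluene, which does not touch isolated alkenes, gives the saturated α-substituted γ-butyrolactone F1 as a mixture at C13. Double deprotonation with LiN(iPr)2 in THF at −78 °C (C3 alkoxide and lactone enolate) and sulfenylation with PhSSPh gives the α-phenylthio lactone F2. Oxidation with NaIO4 in aqueous methanol gives the sulfoxide F3, and heating in toluene at 110 °C brings about the syn-elimination towards the ring hydrogen at C14, which is the usual outcome for α-alkyl-α-sulfinyl butyrolactones. The route is rejoined at 17.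

2. Step 5. Proton delivery to C5 takes place next to the quaternary C4, so turnover may be slow, the face selectivity may erode, and an uncatalysed background isomerisation may lower the enantiomeric purity. The fallback sets out from 7 and gives up the asymmetric catalysis for a resolution. DBU in CH2Cl2 at rt gives the racemic conjugated enone F4, whose enantiomers are separated by preparative chromatography on a cellulose tris(3,5-dimethylphenylcarbamate) stationary phase. The (5R)-enantiomer is 8, where the route is rejoined.

3. Step 6. Allylation of the hindered enolate may be slow enough for proton exchange with the product ketone, which would scramble the enolate position and cause polyallylation, and some electrophile may enter on the face of C1. The fallback sets out from 8 and forms the C9–C11 bond by palladium catalysis instead of direct alkylation. After the same addition of Me2CuLi, the enolate is O-acylated with allyl chloroformate in THF/HMPA to give the allyl enol carbonate F5, which is isolated. Pd(PPh3)4 (zerovalent palladium) in THF at rt then effects a decarboxylative Tsuji–Trost allylation, in which the palladium enolate and the allyl unit recombine regiospecifically at C9 on the convex face. The route is rejoined at 11.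

**Further compounds**

F1 | step 11 | saturated α-substituted γ-butyrolactone from 16 (C13 epimers) | C=C1CC[C@H]2C3(CO[Si](C(C)(C)C)(C(C)(C)C)OC3)[C@H](O)CC[C@@]2(C)[C@@H]1CCC1CCOC1=O
F2 | step 11 | α-phenylthio lactone | C=C1CC[C@H]2C3(CO[Si](C(C)(C)C)(C(C)(C)C)OC3)[C@H](O)CC[C@@]2(C)[C@@H]1CCC1(Sc2ccccc2)CCOC1=O
F3 | step 11 | α-phenylsulfinyl lactone (sulfoxide) | C=C1CC[C@H]2C3(CO[Si](C(C)(C)C)(C(C)(C)C)OC3)[C@H](O)CC[C@@]2(C)[C@@H]1CCC1(S(=O)c2ccccc2)CCOC1=O
F4 | step 5 | racemic conjugated enone (rac-8) | O=C1CCC2C3(CO[Si](C(C)(C)C)(C(C)(C)C)OC3)C4(OCCO4)CCC2=C1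
F5 | step 6 | allyl enol carbonate of the 10-methyl-cis-decal-8-one (C8=C9) | C=CCOC(=O)OC=1CC[C@H]2C3(CO[Si](C(C)(C)C)(C(C)(C)C)OC3)C4(OCCO4)CC[C@@]2(C)C=1
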